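**Plan**
Labels: ring C1 (quaternary carbinol) – C5 (CH–O-angelate) – C6 (lactone O–CH) – C7 – C8 (CH2) – C9 (CHOH) – C10 (CHMe) – back to C1; crotonyl C2–C4; lactone C11 (α-carbon), C12 (C=O), C13 (=CH2).
Cuts, in retrosynthetic order: lactone O–C6 (formed while a C6–O–C9 ether bridge is opened by the C12 acid), C11=C13, C3=C4, the O5–acyl bond, C1–C2, C5–O, C7–H, and last the ring bonds C5–C6 and C9–C10.
Enabling feature: C6 and C9 both carry oxygen and are joined through C7–C8, so C6–C7–C8–C9 plus one oxygen is a furan; C5–C1–C10, oxygenated at its middle carbon, is a 2-oxidoallyl (oxyallyl) cation; their (4+3) union is the cycloheptane.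
Forward order: furan 5 and the cation from 6 close the carbocycle as an 8-oxabicyclo[3.2.1]octenone (step 3); the bicycle then receives H7, O5 and the C2 chain; the γ-lactone ring closes in the last step as the ether bridge opens.
Stereochemistry: C6/C9 (absolute) and C10 from the catalysed cycloaddition; C7, C5 and C1 from exo-face attack on the bicycle; C6 is carried inverted on purpose and corrected by SN2 lactonisation, which makes the C6 and C9 oxygens trans; E from cross-metathesis, Z from angelic acid.

Key step: step 3

Remark: the labels above are used in all names; "exo" is the face of the bicycle syn to the oxygen bridge; it is assumed that the antipode of the squaramide that gives the (1R,2S,5R) adduct is found by testing both, each being accessible.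

Step 1
Reactants: 1 3-bromofuran; 2 oxirane
Product: 4 2-(furan-3-yl)ethanol, via furan-3-yllithium 3 (not isolated)
Conditions: n-BuLi, THF, −78 °C; then 2, BF3·OEt2, −78 °C; H2O
Reagents that add atoms: none
Why: Bromine–lithium exchange at −78 °C gives the 3-lithiofuran without isomerisation to the 2-lithio species, and opening of the BF3-activated epoxide by an aryllithium is a standard two-carbon hydroxyethylation.

Step 2
Reactants: 4 2-(furan-3-yl)ethanol
Product: 5 tert-butyl[2-(furan-3-yl)ethoxy]dimethylsilane
Conditions: TBSCl, imidazole, CH2Cl2, 0 °C → rt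
Reagents that add atoms: tert-butyldimethylsilyl chloride, CC(C)(C)[Si](C)(C)Cl
Why: Silylation of a primary alcohol under standard conditions gives an ether that withstands the base, hydrogenation, enolate, peracid and organolithium steps and is cleaved by the aqueous acid of step 9.

Step 3
Reactants: 5 tert-butyl[2-(furan-3-yl)ethoxy]dimethylsilane; 6 1-bromobutan-2-one
Product: 8 (1R,2S,5R)-6-[2-(tert-butyldimethylsilyloxy)ethyl]-2-methyl-8-oxabicyclo[3.2.1]oct-6-en-3-one, via oxyallyl cation 7 (not isolated)
Conditions: 6 (1.5 equiv), chiral squaramide hydrogen-bond donor [3,5-(CF3)2C6H3NH-squaramide of a tert-leucine 2-arylpyrrolidine amide] (10 mol %), Na2CO3 (powder), toluene–CF3CH2OH 20:1, −20 °C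
Reagents that add atoms: none
Why: Proposed new method: carbonate-mediated enolisation of 6 while its carbonyl oxygen sits in the two N–H bonds of the squaramide, followed by loss of bromide as NaBr, should give the W-shaped (Z) oxyallyl cation 7 held by hydrogen bonds in a chiral pocket, and this three-carbon 2π cation adds across the two furan α-carbons of 5 in an asynchronous (4+3) cycloaddition. The closest known reaction types are the racemic (4+3) cycloaddition of furans with oxyallyl cations generated from α-halo ketones by base in fluorinated alcohols, and the enantioselective (4+3) cycloaddition of alkoxy-substituted oxyallyl cations with furans under squaramide/silyl triflate co-catalysis. The seven-membered carbocycle closes intermolecularly, C5–C6 forming ahead of C9–C10, and the furan oxygen remains as the one-atom bridge of the 8-oxabicyclo[3.2.1]octene. C6 and C9 are created together and their absolute sense is controlled by the catalyst, whose aryl group covers one face of the bound cation, while C10 is controlled by the compact transition state of the W cation, which leaves the methyl equatorial and anti to the oxygen bridge (also the thermodynamic position, so a minor epimer can be converged with mild base). Regioselectivity (CH2 terminus to C6, CHMe terminus to C9) is secured by the higher nucleophilicity of the furan carbon next to the alkyl side chain towards the unhindered cation terminus and by avoiding a methyl/side-chain clash across the bridgehead; cycloaddition is favoured over simple furan alkylation by the s-cis diene and the low temperature, and the weakly ionising medium should suppress the uncatalysed racemic pathway.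

Step 4
Reactants: 8 cycloadduct
Product: 9 (1R,2S,5R,6R)-6-[2-(tert-butyldimethylsilyloxy)ethyl]-2-methyl-8-oxabicyclo[3.2.1]octan-3-one
Conditions: H2 (1 atm), 10% Pd/C, EtOAc, rt
Reagents that add atoms: none
Why: Heterogeneous hydrogenation of a bridged alkene delivers both hydrogens from the exo face, because the endo face is shielded by the three-carbon keto bridge, so H7 ends up syn to the oxygen bridge and the side chain endo (C7 set by substrate control).

Step 5
Reactants: 9 saturated bicyclic ketone
Product: 10 trimethylsilyl enol ether of 9 with the C1=C5 double bond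
Conditions: LiN(iPr)2, Me3SiCl (in situ quench), THF, −78 °C
Reagents that add atoms: chlorotrimethylsilane, C[Si](C)(C)Cl
Why: Kinetic deprotonation with a lithium amide removes a proton from the unsubstituted C5 methylene and not from the methyl-bearing C10, and in situ O-silylation at −78 °C fixes the less substituted silyl enol ether before the enolate can expel the β-oxygen bridge.

Step 6
Reactants: 10 silyl enol ether
Product: 13 (1R,2S,4S,5S,6R)-6-[2-(tert-butyldimethylsilyloxy)ethyl]-4-hydroxy-2-methyl-8-oxabicyclo[3.2.1]octan-3-one, via silyloxy epoxide 11 (not isolated), via silyloxy ketone 12 (not isolated)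
Conditions: mCPBA, CH2Cl2, −20 → 0 °C; then citric acid, MeOH, 0 °C
Reagents that add atoms: meta-chloroperoxybenzoic acid, OOC(=O)c1cccc(Cl)c1
Why: Rubottom oxidation: the peracid epoxidises the electron-rich enol ether on the open exo face (the endo face lies over the ethano bridge and its endo side chain), the silyloxy epoxide rearranges by 1,4-silyl shift, and brief acidic methanolysis removes the trimethylsilyl group but not the primary TBS ether, so the new C5 hydroxyl is syn to the oxygen bridge.

Step 7
Reactants: 13 α-hydroxy ketone; 14 methoxyallene (1-methoxypropa-1,2-diene)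
Product: 16 (1S,2S,3S,4S,5R,7R)-7-[2-(tert-butyldimethylsilyloxy)ethyl]-3-(1-methoxypropa-1,2-dien-1-yl)-4-methyl-8-oxabicyclo[3.2.1]octane-2,3-diol, via 1-lithio-1-methoxyallene 15 (not isolated)
Conditions: 14 (3.5 equiv), n-BuLi (3.3 equiv), THF, −40 °C; then 13, −78 °C; H2O
Reagents that add atoms: none
Why: 1,2-Addition of lithiated methoxyallene, a compact acyl-anion equivalent, to a ketone: the first equivalent forms the C5 lithium alkoxide and the next adds to C1 from the exo face, the endo face being closed by the ethano bridge and the endo side chain, which puts C2 syn and the tertiary hydroxyl anti to the oxygen bridge.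

Step 8
Reactants: 16 diol; 17 angelic acid [(Z)-2-methylbut-2-enoic acid]
Product: 19 O5-angelate of 16 [C5 ester of (Z)-2-methylbut-2-enoic acid; C1 hydroxyl free], via mixed anhydride 18 (not isolated)
Conditions: 17, 2,4,6-trichlorobenzoyl chloride, Et3N, toluene, rt; then 16, toluene, 75 °C
Reagents that add atoms: none
Why: Yamaguchi-type esterification through the preformed mixed anhydride, run without a nucleophilic catalyst, is the established way to transfer the angeloyl group without Z-to-E isomerisation, and only the secondary C5 hydroxyl can react because the C1 hydroxyl is tertiary and the enone that could undergo oxa-Michael addition is still masked as the base-stable allenyl ether.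

Step 9
Reactants: 19 angelate
Product: 20 vinyl ketone with free primary alcohol [C1 bears OH and prop-2-enoyl; C7 bears CH2CH2OH]
Conditions: H2SO4 (1 M aq.), THF, 0 °C → rt
Reagents that add atoms: water, O
Why: Aqueous acid protonates the central allene carbon of the 1-methoxyallenyl carbinol, the oxocarbenium ion is hydrated and loses methanol to give the α'-hydroxy vinyl ketone (the standard unmasking of methoxyallene adducts), and the same medium cleaves the primary TBS ether while the ester and the ether bridge stay.

Step 10
Reactants: 20 vinyl ketone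
Product: 21 (E)-but-2-enoyl (crotonyl) ketone with free primary alcohol
Conditions: (Z)-but-2-ene (excess), second-generation Hoveyda–Grubbs catalyst RuCl2(H2IMes)(=CH-C6H4-2-OiPr) (5 mol %), CH2Cl2, 40 °C, sealed tube
Reagents that add atoms: (Z)-but-2-ene, C/C=C\C
Why: Olefin cross-metathesis of a vinyl ketone with an excess of a simple internal olefin gives the E-enone under thermodynamic control, and the trisubstituted, electron-poor angelate olefin is inert to the ruthenium carbene.

Step 11
Reactants: 21 crotonyl ketone alcohol
Product: 22 aldehyde [C7 bears CH2CHO]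
Conditions: Dess–Martin periodinane, CH2Cl2, 0 °C → rt
Reagents that add atoms: none
Why: Dess–Martin oxidation converts the only primary alcohol into the aldehyde under near-neutral conditions that leave the tertiary α-ketol, the enone and the angelate untouched.

Step 12
Reactants: 22 aldehyde
Product: 24 α-methylene aldehyde [C7 bears C(=CH2)CHO], via Mannich base 23 (not isolated)
Conditions: CH2=NMe2+ I− (Eschenmoser's salt), Et3N, CH2Cl2, rt
Reagents that add atoms: N,N-dimethylmethyleneiminium iodide, C=[N+](C)C.[I-]
Why: Mannich reaction of the aldehyde with the preformed iminium salt followed by amine-induced loss of dimethylamine is the standard α-methylenation of aldehydes, and C11 is the only readily enolisable position because the C2 ketone has no α-hydrogen on C1.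

Step 13
Reactants: 24 α-methylene aldehyde
Product: 25 2-substituted acrylic acid [C7 bears C(=CH2)CO2H]
Conditions: NaClO2, NaH2PO4, 2-methylbut-2-ene, t-BuOH/H2O, 0 °C → rt
Reagents that add atoms: sodium chlorite, [Na+].[O-]Cl=O
Why: Pinnick oxidation converts the enal into the acrylic acid, the alkene scavenger removing hypochlorous acid before it can attack the enone, the angelate or the new methylene group.

Step 14
Reactants: 25 acrylic acid
Product: 28 CNP0149130.1 (target), via silyl ester 26 (not isolated), via silylated lactone 27 (not isolated)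
Conditions: MeC(OSiMe3)=NSiMe3 (BSA), CH2Cl2, rt; then Me3SiOTf (0.3 equiv), −20 → 0 °C; then HCl (0.5 M aq.), THF, 0 °C
Reagents that add atoms: none
Why: Proposed new method: silylation turns the acid into a trimethylsilyl ester and caps the tertiary hydroxyl, catalytic Me3SiOTf then silylates the bridging ether oxygen, and the ester carbonyl oxygen, held on the endo face anti-periplanar to the C6–O bond, displaces the oxonium oxygen at C6 in a 5-exo-tet SN2 step with inversion, which closes the cis-fused lactone, passes the silyl group on and leaves the bridge oxygen on C9 with retention (freed on acidic work-up); the closest known reaction types are the cleavage of cyclic ethers through silyl oxonium ions, the acid-promoted acetolysis of oxygen-bridged bicycles with inversion at the attacked carbon, and anti 5-exo lactonisation onto iodonium or epoxide electrophiles.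

**Compound list**
1 | 3-bromofuran | Brc1ccoc1 | starting material
2 | oxirane | C1CO1 | starting material
3 | furan-3-yllithium | [Li]c1ccoc1 | intermediate (not isolated)
4 | 2-(furan-3-yl)ethanol | OCCc1ccoc1 | intermediate
5 | tert-butyl[2-(furan-3-yl)ethoxy]dimethylsilane | CC(C)(C)[Si](C)(C)OCCc1ccoc1 | intermediate
6 | 1-bromobutan-2-one | CCC(=O)CBr | starting material
7 | (Z)-2-oxidobut-2-en-1-ylium (1-methyl oxyallyl cation, methyl cis to oxygen) | C/C=C(\[O-])[CH2+] | intermediate (not isolated)
8 | (1R,2S,5R)-6-[2-(tert-butyldimethylsilyloxy)ethyl]-2-methyl-8-oxabicyclo[3.2.1]oct-6-en-3-one (labels 6R,9R,10S; methyl anti to the oxygen bridge) | O1[C@H]2C(CCO[Si](C)(C)C(C)(C)C)=C[C@@H]1[C@H](C)C(=O)C2 | intermediate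
9 | (1R,2S,5R,6R)-6-[2-(tert-butyldimethylsilyloxy)ethyl]-2-methyl-8-oxabicyclo[3.2.1]octan-3-one (labels 6R,7R,9R,10S; side chain endo) | O1[C@H]2[C@H](CCO[Si](C)(C)C(C)(C)C)C[C@@H]1[C@H](C)C(=O)C2 | intermediate
10 | trimethylsilyl enol ether of 9, C1(OSiMe3)=C5 (labels 6S,7R,9R,10S) | O1[C@H]2[C@H](CCO[Si](C)(C)C(C)(C)C)C[C@@H]1[C@H](C)C(O[Si](C)(C)C)=C2 | intermediate
11 | exo C1,C5-epoxide of 10 (epoxide oxygen syn to the bridge, OSiMe3 on C1) | O1[C@H]2[C@H](CCO[Si](C)(C)C(C)(C)C)C[C@@H]1[C@H](C)[C@@]3(O[Si](C)(C)C)O[C@@H]23 | intermediate (not isolated)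
12 | C5-(trimethylsilyloxy) ketone, silyloxy group syn to the bridge | O1[C@H]2[C@H](CCO[Si](C)(C)C(C)(C)C)C[C@@H]1[C@H](C)C(=O)[C@H]2O[Si](C)(C)C | intermediate (not isolated)
13 | (1R,2S,4S,5S,6R)-6-[2-(tert-butyldimethylsilyloxy)ethyl]-4-hydroxy-2-methyl-8-oxabicyclo[3.2.1]octan-3-one (labels 5S,6S,7R,9R,10S; C5–OH syn to the bridge) | O1[C@H]2[C@H](CCO[Si](C)(C)C(C)(C)C)C[C@@H]1[C@H](C)C(=O)[C@H]2O | intermediate
14 | methoxyallene (1-methoxypropa-1,2-diene) | COC=C=C | starting material
15 | 1-lithio-1-methoxypropa-1,2-diene | [Li]C(OC)=C=C | intermediate (not isolated)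
16 | (1S,2S,3S,4S,5R,7R)-7-[2-(tert-butyldimethylsilyloxy)ethyl]-3-(1-methoxypropa-1,2-dien-1-yl)-4-methyl-8-oxabicyclo[3.2.1]octane-2,3-diol (labels 1S,5S,6S,7R,9R,10S; C1–OH anti, C2 syn to the bridge) | O1[C@H]2[C@H](CCO[Si](C)(C)C(C)(C)C)C[C@@H]1[C@H](C)[C@@](O)(C(OC)=C=C)[C@H]2O | intermediate
17 | angelic acid, (Z)-2-methylbut-2-enoic acid | C/C=C(/C)C(=O)O | starting material
18 | angelic 2,4,6-trichlorobenzoic mixed anhydride | C/C=C(/C)C(=O)OC(=O)c1c(Cl)cc(Cl)cc1Cl | intermediate (not isolated)
19 | O5-angelate of 16 (labels 1S,5S,6S,7R,9R,10S) | O1[C@H]2[C@H](CCO[Si](C)(C)C(C)(C)C)C[C@@H]1[C@H](C)[C@@](O)(C(OC)=C=C)[C@H]2OC(=O)/C(C)=C\C | intermediate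
20 | bicyclic vinyl ketone: C1(OH)(prop-2-enoyl), C5 angelate, C7 CH2CH2OH (labels 1S,5S,6S,7R,9R,10S) | O1[C@H]2[C@H](CCO)C[C@@H]1[C@H](C)[C@@](O)(C(=O)C=C)[C@H]2OC(=O)/C(C)=C\C | intermediate
21 | bicyclic (E)-crotonyl ketone: C1(OH)[(E)-but-2-enoyl], C5 angelate, C7 CH2CH2OH (labels 1S,5S,6S,7R,9R,10S) | O1[C@H]2[C@H](CCO)C[C@@H]1[C@H](C)[C@@](O)(C(=O)/C=C/C)[C@H]2OC(=O)/C(C)=C\C | intermediate
22 | aldehyde: 21 with C7 CH2CHO (labels 1S,5S,6S,7S,9R,10S) | O1[C@H]2[C@H](CC=O)C[C@@H]1[C@H](C)[C@@](O)(C(=O)/C=C/C)[C@H]2OC(=O)/C(C)=C\C | intermediate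
23 | Mannich base: 22 with CH2NMe2 on C11 (C11 configuration not controlled) | O1[C@H]2[C@H](C(CN(C)C)C=O)C[C@@H]1[C@H](C)[C@@](O)(C(=O)/C=C/C)[C@H]2OC(=O)/C(C)=C\C | intermediate (not isolated)
24 | α-methylene aldehyde: C7 C(=CH2)CHO (labels 1S,5S,6S,7S,9R,10S) | O1[C@H]2[C@H](C(=C)C=O)C[C@@H]1[C@H](C)[C@@](O)(C(=O)/C=C/C)[C@H]2OC(=O)/C(C)=C\C | intermediate
25 | acrylic acid: C7 C(=CH2)CO2H (labels 1S,5S,6S,7S,9R,10S) | O1[C@H]2[C@H](C(=C)C(=O)O)C[C@@H]1[C@H](C)[C@@](O)(C(=O)/C=C/C)[C@H]2OC(=O)/C(C)=C\C | intermediate
26 | trimethylsilyl ester and C1 trimethylsilyl ether of 25 | O1[C@H]2[C@H](C(=C)C(=O)O[Si](C)(C)C)C[C@@H]1[C@H](C)[C@@](O[Si](C)(C)C)(C(=O)/C=C/C)[C@H]2OC(=O)/C(C)=C\C | intermediate (not isolated)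
27 | 1,9-bis(trimethylsilyl) ether of 28 | C=C1C(=O)O[C@@H]2[C@H]1C[C@@H](O[Si](C)(C)C)[C@H](C)[C@@](O[Si](C)(C)C)(C(=O)/C=C/C)[C@H]2OC(=O)/C(C)=C\C | intermediate (not isolated)
28 | CNP0149130.1: [(3aS,5R,6S,7S,8S,8aR)-7-[(E)-but-2-enoyl]-5,7-dihydroxy-6-methyl-3-methylidene-2-oxo-3,3a,4,5,6,7,8,8a-octahydro-2H-cyclohepta[b]furan-8-yl] (Z)-2-methylbut-2-enoate (labels 1S,5S,6R,7S,9R,10S) | C=C1C(=O)O[C@@H]2[C@H]1C[C@@H](O)[C@H](C)[C@@](O)(C(=O)/C=C/C)[C@H]2OC(=O)/C(C)=C\C | target

**Step count**
Total: 14 steps. Longest linear sequence: 14 steps, from 3-bromofuran 1 to 28; 2, 6, 14 and 17 are bought.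

**Steps most likely to fail**

Step 3. The cation may form and react outside the chiral hydrogen-bonding pocket, giving racemic or poorly enriched product. Enolisation by the solid base may also be too slow in the weakly ionising medium, and regiocontrol could erode. The fallback uses known chemistry and sets out from 5 and 6. The cycloaddition is run without catalyst under the established conditions for α-halo ketones (Et3N, CF3CH2OH, rt), which should give the racemic cycloadduct F1 with the same regio- and relative configuration. The enantiomers are then separated by preparative supercritical-fluid chromatography on a chiral stationary phase, and the (1R,2S,5R) enantiomer re-enters the route as 8.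

Step 14. Displacement at C6 may be too slow, because the neighbouring acyloxy group on C5 and the endo substituent lower its reactivity. Cleavage at C9 (6-exo attack of the same carboxyl), α-ketol rearrangement or isomerisation of the angelate could then take over. The fallback uses known reactions and sets out from 25.
- Me2BBr (CH2Cl2, −78 → 0 °C) cleaves the bridge; bromide is expected to attack the less hindered, electronically unbiased C9 with inversion and leave the C6 hydroxyl with retention, giving the bromo hydroxy acid F2.
- Mitsunobu lactonisation (PPh3, DIAD, THF, 0 °C) closes the γ-lactone with inversion at C6 to the bromo lactone F3.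
- HCO2Cs (DMF, 50 °C) exchanges the C9 bromide for formate with a second inversion, giving the C9 formate F4.
- Mild methanolysis (NaHCO3, MeOH, 0 °C) removes the formyl group and the sequence comes back at 28.

Step 8. Acylation of the hindered axial C5 hydroxyl next to the quaternary carbinol may be slow, so that Z-to-E isomerisation of the angeloyl unit (tiglate formation) and thermal loss of the allenyl ether compete. The fallback builds the Z olefin on the ester and does not transfer it; it sets out from 16. O5 is acylated with 2-[bis(2,2,2-trifluoroethoxy)phosphoryl]propanoic acid (DCC, cat. DMAP, CH2Cl2) to the phosphonate ester F5. Still–Gennari olefination with acetaldehyde (KN(SiMe3)2, 18-crown-6, THF, −78 °C; two equivalents of base because the tertiary hydroxyl is also deprotonated) should then give the (Z)-2-methylbut-2-enoate, rejoining the route at 19.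

Further compounds
F1 | step 3 | racemic 6-[2-(tert-butyldimethylsilyloxy)ethyl]-2-methyl-8-oxabicyclo[3.2.1]oct-6-en-3-one (methyl anti to the bridge, both enantiomers) | O1[C@H]2C(CCO[Si](C)(C)C(C)(C)C)=C[C@@H]1[C@H](C)C(=O)C2.O1[C@@H]2C(CCO[Si](C)(C)C(C)(C)C)=C[C@H]1[C@@H](C)C(=O)C2
F2 | step 14 | monocyclic bromo hydroxy acid from 25: C6–OH retained, C9–Br inverted (9S), C7 C(=CH2)CO2H | C=C(C(=O)O)[C@@H]1C[C@H](Br)[C@H](C)[C@@](O)(C(=O)/C=C/C)[C@@H](OC(=O)/C(C)=C\C)[C@H]1O
F3 | step 14 | 9-bromo-9-deoxy analogue of 28 with inverted C9 (9S) | C=C1C(=O)O[C@@H]2[C@H]1C[C@H](Br)[C@H](C)[C@@](O)(C(=O)/C=C/C)[C@H]2OC(=O)/C(C)=C\C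
F4 | step 14 | 9-O-formyl derivative of 28 | C=C1C(=O)O[C@@H]2[C@H]1C[C@@H](OC=O)[C@H](C)[C@@](O)(C(=O)/C=C/C)[C@H]2OC(=O)/C(C)=C\C
F5 | step 8 | O5-{2-[bis(2,2,2-trifluoroethoxy)phosphoryl]propanoate} of 16 (phosphonate α-carbon not controlled) | O1[C@H]2[C@H](CCO[Si](C)(C)C(C)(C)C)C[C@@H]1[C@H](C)[C@@](O)(C(OC)=C=C)[C@H]2OC(=O)C(C)P(=O)(OCC(F)(F)F)OCC(F)(F)F
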